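Remark: atom labels C1–C15 are daucane locants, defined in the first section. One assumption is made: the kinetic Buchner product 4 isomerises with triethylamine to the 3,4‑dihydro isomer 5, as the parent phenyl compound does.

## Analysis of the target

Target 18 is the 6‑O‑vanillate of a daucane triol. The core is a trans‑fused bicyclo[5.3.0]decane: C1 is the quaternary ring‑fusion carbon carrying methyl C15, C4 a tertiary carbinol carrying the isopropyl group, C5 the ring‑fusion methine, C6 the acylated carbinol, C7=C8 a trisubstituted olefin with methyl C14 on C8, C9 a free allylic carbinol and C10 a methylene. There are five stereocentres (1R,4R,5S,6S,9R). C15, 4‑OH and 9‑OH lie on one face (β); H‑5, the isopropyl group and the 6‑O‑acyl group lie on the other (α). The sensitive parts are the 1,4‑dioxygenated 2‑ene (ionisation, allylic transposition), the tertiary alcohol 1,3 to the ester (acyl migration, dehydration) and the free phenol of the ester. The hard points are three. First, the quaternary C1 sits next to C5 in a trans fusion, and a bicyclic C5 that is epimerisable next to a carbonyl tends to go cis. Second, C4 is fully substituted next to C5. Third, the two secondary allylic oxygens at C6 and C9 are trans across the ring, and only the more hindered one is acylated. The feature that invites the key step: C1, C10, C9, C8, C7 and C6, with C14 on C8 "para" to C1, have the carbon pattern of a p‑tolyl ring. C5 is the only atom of the seven‑membered ring outside that pattern, and its neighbour C4 is oxygenated. The seven‑membered ring is therefore a tolyl ring plus one carbon, and the C6–O/C9–O pair across C7=C8 is the imprint of a ring diene plus O2.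

## Retrosynthetic reasoning

18 ⇒ 17 ⇒ 16 ⇒ 13 + 14. The phenol is unmasked last (aryl acetate 17). The C9 carbinol is traced back to a ketone (16), and the ester C–O bond at C6 is cut to hydroxy enone 13 and acid 14. The cut is made here because in 13 the C6 hydroxyl is the only secondary alcohol, so C6 and C9 are told apart by oxidation level and the terpenoid needs no protecting group. The forward steps are an esterification of a hindered alcohol and a reagent‑controlled 1,2‑reduction of the enone.

13 ⇒ 12 ⇒ 11. Both C–O bonds at C6 and C9 are cut together. Hydroxy enone 13 is the Kornblum–DeLaMare product of the 6,9‑endoperoxide 12, which is the [4+2] adduct of O2 with the ring diene C6=C7–C8=C9 of 11. This gives the 1,4‑oxygen pattern, the C7=C8 olefin and the C6 configuration in one operation. The forward reaction must add O2 on the face opposite C15 and then remove H‑9 rather than H‑6.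

11 ⇒ 10. The C4–isopropyl bond is cut. In ketone 10 the carbonyl on C4 is flanked by C5, which carries C6 on the β face, so an isopropyl organometallic should enter from the α face, as the target requires. It is done before C6 is oxygenated, so that C4 and C6 are never carbonyls at the same time.

10 ⇒ 8 ⇒ 7 ⇒ 6 ⇒ 5. Methyl C15 is disconnected from C1. A direct enantioselective conjugate methylation of the tetrasubstituted enone 5 has no close precedent. C15 is therefore brought in as the methylene of a cyclopropane (C1–C15–C5) in 8. Reductive cleavage of the C5–C15 bond of 8 gives the C1 methyl and a C4 enolate whose protonation sets H‑5. The cyclopropane comes from hydroxyl‑directed cyclopropanation of allylic alcohol 6 (giving 7), and 6 comes from CBS reduction of the achiral trienone 5. The temporary C4 carbinol carries the absolute configuration to C1 and is then oxidised away.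

5 ⇒ 4 ⇒ 3 ⇒ 1. The key cut removes C5 from between C1 and C6 and opens the C5–C1 bond. The seven‑membered ring falls back to the tolyl ring of diazoketone 3, and C5 becomes the diazo carbon next to the C4 carbonyl. Forward, an intramolecular Buchner reaction builds both rings from an arylpropanoic acid derivative. Diazoketone 3 comes from commercial acid 1 via chloride 2.

## Alternatives that were turned down

Alternative 1: the textbook route. The C7=C8 bond is cut; the forward key step is ring‑closing metathesis of cyclopentane diene A1. It was turned down for step economy and control. A1 needs the quaternary C1, C4 and C5 built stepwise on a cyclopentane. C6 and C9 are acyclic carbinols that each need a separate reagent‑controlled addition. The metathesis must close a trisubstituted olefin next to a carbinol that is flanked by two fully substituted carbons. The two secondary allylic alcohols then have to be told apart with protecting groups.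

Alternative 2: seven‑membered ring first by desymmetrisation. The C1–C2 and C4–C5 bonds are cut. Forward, a copper‑catalysed enantioselective conjugate addition of a masked 4‑methyl‑3‑oxopentyl nucleophile to the symmetric dienone A2 (from a furan/oxyallyl (4+3) adduct) sets C1 and gives diketone A3. An intramolecular aldol of A3 then closes the five‑membered ring. It was turned down because that aldol must deliver the side chain from an axial position on C1, which places H‑5 cis to C15. C5 then sits next to a C6 ketone in a bicycle with no thermodynamic bias towards the trans fusion. C9 would also need a separate allylic oxidation.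

Alternative 3: chiral‑pool ring contraction. The C3=C4 ring bond of (S)‑terpinen‑4‑ol A4 would be cleaved by ozonolysis and the chain re‑closed by aldol condensation to enal A5, which carries the C4 carbinol intact. The C7–C10 unit would then be annulated. It was turned down for two reasons. The aldehyde α‑carbon is flanked by two tertiary β‑hydroxyl groups after the aldol, so dehydration has no reason to go towards C1 rather than C4, and retro‑aldol threatens. The new C1–C10 bond would also have to form on the face of the isopropyl group, with nothing in A5 to direct it there.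

Key step: step 2

## Steps

Step 1
Reactants: 1 3‑(4‑methylphenyl)propanoic acid
Product: 3 1‑diazo‑4‑(4‑methylphenyl)butan‑2‑one, via 3‑(4‑methylphenyl)propanoyl chloride 2 (not isolated)
Conditions: (COCl)2, cat. DMF, CH2Cl2, 0 °C → rt; then TMSCHN2 (2.2 equiv), THF/MeCN, 0 °C
Reagents that add atoms: trimethylsilyldiazomethane, C[Si](C)(C)C=[N+]=[N-]
Why: Acylation of a diazomethane equivalent by an acid chloride (Arndt–Eistert type diazoketone synthesis); the chloride removes the silyl group and no stereocentre is involved.

Step 2
Reactants: 3 1‑diazo‑4‑(4‑methylphenyl)butan‑2‑one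
Product: 5 6‑methyl‑3,4‑dihydroazulen‑1(2H)‑one, via 6‑methyl‑3,8a‑dihydroazulen‑1(2H)‑one 4 (not isolated)
Conditions: Rh2(OAc)4 (1 mol %), CH2Cl2, reflux, slow addition of 3; then Et3N, CH2Cl2, rt
Reagents that add atoms: none
Why: Rh2(OAc)4 turns 3 into a rhodium carbenoid that cyclopropanates the ipso/ortho bond of the tolyl ring, closing the five‑membered ring by attack of C5 on C1 through the three‑atom tether (exo mode) to give a norcaradiene. Disrotatory 6π electrocyclic opening of the norcaradiene then inserts C5 between C1 and C6 and turns the benzene ring into the seven‑membered ring of 4. This is the intramolecular Buchner reaction; the closest precedent is the conversion of 1‑diazo‑4‑arylbutan‑2‑ones into 3,8a‑dihydroazulen‑1(2H)‑ones and their amine‑mediated isomerisation to 3,4‑dihydroazulen‑1(2H)‑ones. The para methyl group makes the two ortho bonds equivalent, so one constitutional isomer should form, with C14 on C8. The only stereocentre formed (C5 of 4) is racemic and is erased on purpose when Et3N moves the C1=C10 double bond into conjugation as C5=C1, giving the achiral trienone 5 with its carbonyl on C4; no stereocontrol is needed. The selectivity needed is chemoselectivity for cyclopropanation over aromatic or benzylic C–H insertion and carbene dimerisation. It is secured by the electron‑rich tolyl ring, the carboxylate catalyst, slow addition, and exclusion of acid, which would rearomatise 4.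

Step 3
Reactants: 5 6‑methyl‑3,4‑dihydroazulen‑1(2H)‑one
Product: 6 (S)‑6‑methyl‑1,2,3,4‑tetrahydroazulen‑1‑ol
Conditions: (R)‑Me‑CBS (0.15 equiv), catecholborane (1.5 equiv), toluene, −78 °C; cold basic work‑up
Reagents that add atoms: none
Why: Corey–Bakshi–Shibata reduction of a 2,3‑disubstituted cyclopentenone, with the fully substituted vinyl carbon C5 as the large group and CH2 as the small one; the (R)‑catalyst should give the (S)‑carbinol at C4, and catecholborane at low temperature avoids hydroboration of the triene.

Step 4
Reactants: 6 (S)‑6‑methyl‑1,2,3,4‑tetrahydroazulen‑1‑ol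
Product: 7 (1S)‑6‑methyl‑1,2,3,4‑tetrahydro‑3a,8a‑methanoazulen‑1‑ol (cyclopropane C1–C15–C5, methano bridge cis to the hydroxyl)
Conditions: Et2Zn (2.2 equiv), CH2I2 (2.2 equiv), CH2Cl2, −20 → 0 °C
Reagents that add atoms: diiodomethane, ICI
Why: Hydroxyl‑directed Simmons–Smith (Furukawa) cyclopropanation of a cyclopent‑2‑enol; the zinc alkoxide delivers the carbenoid to the adjacent C5=C1 bond on its own face, which fixes C1 (and the temporary C5) relative to C4 and leaves the distal diene untouched.

Step 5
Reactants: 7 cyclopropyl carbinol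
Product: 8 6‑methyl‑3,4‑dihydro‑3a,8a‑methanoazulen‑1(2H)‑one (cyclopropyl ketone, configuration at C1 and C5 as in 7)
Conditions: Dess–Martin periodinane, NaHCO3, CH2Cl2, 0 °C → rt
Reagents that add atoms: none
Why: Buffered Dess–Martin oxidation of a secondary cyclopropyl carbinol without a cationic intermediate; the C4 stereocentre has passed its information to C1 and is removed.

Step 6
Reactants: 8 cyclopropyl ketone
Product: 10 (3aR,8aR)‑3a,6‑dimethyl‑3,3a,4,8a‑tetrahydroazulen‑1(2H)‑one (trans‑fused), via samarium(III) trienolate 9 (not isolated)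
Conditions: SmI2 (2.5 equiv), THF–HMPA, t‑BuOH (2.5 equiv), −78 °C; pH 7 buffer at −78 °C; used crude
Reagents that add atoms: none
Why: Reductive ring opening of a cyclopropyl ketone: the ketyl cleaves the exocyclic C5–C15 bond, which overlaps with the carbonyl and diene π systems, and a second electron plus t‑BuOH turns C15 into the C1 methyl. Kinetic protonation of trienolate 9 at its α‑carbon C5, from the face opposite the new angular methyl, should place H‑5 trans to C15.

Step 7
Reactants: 10 trans‑fused dienyl ketone
Product: 11 (1R,3aR,8aR)‑3a,6‑dimethyl‑1‑(propan‑2‑yl)‑1,2,3,3a,4,8a‑hexahydroazulen‑1‑ol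
Conditions: i‑PrLi (3 equiv), anhydrous CeCl3 (3.2 equiv), THF, −78 °C
Reagents that add atoms: isopropyllithium, [Li]C(C)C
Why: Organocerium (Imamoto) 1,2‑addition to an easily enolised ketone; the reagent should attack C4 from the α face, opposite C6 on C5 and opposite C15, giving 4α‑isopropyl and 4β‑OH and fixing C5.

Step 8
Reactants: 11 diene carbinol
Product: 13 (1R,3aR,8S,8aS)‑1,8‑dihydroxy‑3a,6‑dimethyl‑1‑(propan‑2‑yl)‑2,3,3a,4,8,8a‑hexahydroazulen‑5(1H)‑one, via 6α,9α‑epidioxide 12 (not isolated)
Conditions: O2, rose bengal (2 mol %), visible light, MeOH–CH2Cl2, −20 °C; then Et3N (2 equiv), 0 °C → rt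
Reagents that add atoms: dioxygen, O=O
Why: [4+2] cycloaddition of singlet oxygen to the s‑cis ring diene, on the face opposite the axial C15 methyl (methanol mutes hydrogen‑bond direction by the 4‑OH), sets the C6–O bond α. Kornblum–DeLaMare fragmentation with Et3N should remove the more accessible H‑9, giving the C9 ketone and the free 6α‑hydroxyl.

Step 9
Reactants: 13 hydroxy enone; 14 4‑acetoxy‑3‑methoxybenzoic acid
Product: 16 (1R,3aR,8S,8aS)‑1‑hydroxy‑3a,6‑dimethyl‑5‑oxo‑1‑(propan‑2‑yl)‑1,2,3,3a,4,5,8,8a‑octahydroazulen‑8‑yl 4‑acetoxy‑3‑methoxybenzoate, via mixed anhydride 15 (not isolated)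
Conditions: 14, 2,4,6‑trichlorobenzoyl chloride, Et3N, THF, rt; then 13, DMAP, toluene, rt → 40 °C
Reagents that add atoms: none
Why: Yamaguchi esterification of a hindered secondary alcohol; the tertiary 4‑OH is inert and C9 is a ketone, so only the C6 oxygen can be acylated.

Step 10
Reactants: 16 keto ester
Product: 17 (1R,3aR,5R,8S,8aS)‑1,5‑dihydroxy‑3a,6‑dimethyl‑1‑(propan‑2‑yl)‑1,2,3,3a,4,5,8,8a‑octahydroazulen‑8‑yl 4‑acetoxy‑3‑methoxybenzoate
Conditions: (S)‑Me‑CBS (0.5 equiv), catecholborane (3 equiv), toluene–CH2Cl2, −78 °C
Reagents that add atoms: none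
Why: CBS 1,2‑reduction of an α‑methyl enone under reagent control, with the vinyl carbon C8 as the large group; the (S)‑catalyst should give the (9R) carbinol, which is also the alcohol expected from hydride attack opposite C15.

Step 11
Reactants: 17 aryl acetate
Product: 18 (1R,3aR,5R,8S,8aS)‑1,5‑dihydroxy‑3a,6‑dimethyl‑1‑(propan‑2‑yl)‑1,2,3,3a,4,5,8,8a‑octahydroazulen‑8‑yl 4‑hydroxy‑3‑methoxybenzoate (target)
Conditions: K2CO3 (0.5 equiv), MeOH, 0 °C, 20 min; NH4Cl work‑up
Reagents that add atoms: none
Why: Chemoselective methanolysis of a phenyl acetate, which reacts far faster than the hindered benzoate; the liberated phenoxide further deactivates the vanillate carbonyl.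

## Compound list

1 | 3‑(4‑methylphenyl)propanoic acid | Cc1ccc(CCC(=O)O)cc1 | starting material
2 | 3‑(4‑methylphenyl)propanoyl chloride | Cc1ccc(CCC(=O)Cl)cc1 | intermediate (not isolated)
3 | 1‑diazo‑4‑(4‑methylphenyl)butan‑2‑one | Cc1ccc(CCC(=O)C=[N+]=[N-])cc1 | intermediate
4 | 6‑methyl‑3,8a‑dihydroazulen‑1(2H)‑one (racemic) | O=C1CCC2=CC=C(C)C=CC12 | intermediate (not isolated)
5 | 6‑methyl‑3,4‑dihydroazulen‑1(2H)‑one | O=C1CCC2=C1C=CC(C)=CC2 | intermediate
6 | (S)‑6‑methyl‑1,2,3,4‑tetrahydroazulen‑1‑ol | O[C@H]1CCC2=C1C=CC(C)=CC2 | intermediate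
7 | (1S)‑6‑methyl‑1,2,3,4‑tetrahydro‑3a,8a‑methanoazulen‑1‑ol, methano bridge cis to OH | O[C@H]1CC[C@]23C[C@@]13C=CC(C)=CC2 | intermediate
8 | 6‑methyl‑3,4‑dihydro‑3a,8a‑methanoazulen‑1(2H)‑one, configuration as in 7 | O=C1CC[C@]23C[C@@]13C=CC(C)=CC2 | intermediate
9 | samarium(III) trienolate of 10 (O‑bound SmI2) | C[C@@]12CC=C(C)C=CC1=C(O[Sm](I)I)CC2 | intermediate (not isolated)
10 | (3aR,8aR)‑3a,6‑dimethyl‑3,3a,4,8a‑tetrahydroazulen‑1(2H)‑one | O=C1CC[C@]2(C)CC=C(C)C=C[C@@H]12 | intermediate
11 | (1R,3aR,8aR)‑3a,6‑dimethyl‑1‑(propan‑2‑yl)‑1,2,3,3a,4,8a‑hexahydroazulen‑1‑ol | CC(C)[C@]1(O)CC[C@]2(C)CC=C(C)C=C[C@@H]12 | intermediate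
12 | 6α,9α‑epidioxide of 11 (peroxide bridge on the face opposite C15) | CC(C)[C@]1(O)CC[C@]2(C)C[C@@H]3OO[C@@H](C=C3C)[C@@H]12 | intermediate (not isolated)
13 | (1R,3aR,8S,8aS)‑1,8‑dihydroxy‑3a,6‑dimethyl‑1‑(propan‑2‑yl)‑2,3,3a,4,8,8a‑hexahydroazulen‑5(1H)‑one | CC(C)[C@]1(O)CC[C@]2(C)CC(=O)C(C)=C[C@H](O)[C@@H]12 | intermediate
14 | 4‑acetoxy‑3‑methoxybenzoic acid | COc1cc(C(=O)O)ccc1OC(C)=O | starting material
15 | 4‑acetoxy‑3‑methoxybenzoic 2,4,6‑trichlorobenzoic anhydride | COc1cc(C(=O)OC(=O)c2c(Cl)cc(Cl)cc2Cl)ccc1OC(C)=O | intermediate (not isolated)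
16 | 6‑O‑(4‑acetoxy‑3‑methoxybenzoyl) ester of 13 (C9 ketone) | COc1cc(C(=O)O[C@H]2C=C(C)C(=O)C[C@@]3(C)CC[C@@](O)(C(C)C)[C@H]23)ccc1OC(C)=O | intermediate
17 | (9R)‑alcohol of 16 (O‑acetyl derivative of the target) | COc1cc(C(=O)O[C@H]2C=C(C)[C@H](O)C[C@@]3(C)CC[C@@](O)(C(C)C)[C@H]23)ccc1OC(C)=O | intermediate
18 | (1R,3aR,5R,8S,8aS)‑1,5‑dihydroxy‑3a,6‑dimethyl‑1‑(propan‑2‑yl)‑1,2,3,3a,4,5,8,8a‑octahydroazulen‑8‑yl 4‑hydroxy‑3‑methoxybenzoate | COc1cc(C(=O)O[C@H]2C=C(C)[C@H](O)C[C@@]3(C)CC[C@@](O)(C(C)C)[C@H]23)ccc1O | target

## Step count and least certain steps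

Total: 11 steps. Longest linear sequence: 11 steps (1 → 18; acid 14 enters in step 9).

Step 2 (key step). The carbenoid may insert into an aromatic or benzylic C–H bond or dimerise instead of cyclopropanating the ring, and traces of acid would rearomatise the cycloheptatriene, so the ring expansion would be lost. Fallback, from 1 back to 5: Birch reduction of 1 would give 3‑(4‑methylcyclohexa‑1,4‑dien‑1‑yl)propanoic acid F1, which is converted as in step 1 into 1‑diazo‑4‑(4‑methylcyclohexa‑1,4‑dien‑1‑yl)butan‑2‑one F2. Copper‑ or rhodium‑catalysed intramolecular cyclopropanation of the tether‑bearing ring olefin, now an ordinary alkene cyclopropanation, would give the tricyclic cyclopropyl ketone F3. Bromine addition to the remaining trisubstituted double bond would give dibromide F4. Double dehydrobromination with DBU would give 4, which Et3N isomerises to 5.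

Step 6. Protonation of the trienolate may be poorly face‑selective, or may occur at C7/C9, and the product can epimerise at C5 or slip into conjugation, because the cis fusion and the conjugated dienone are the thermodynamic sinks. Fallback, from 8 back to 13: the isopropyl group is added before the cyclopropane is cleaved. Isopropylcerium addition to 8, opposite the methano bridge, would give the tertiary cyclopropyl carbinol F5. Photooxygenation, with the bridge now shielding the β face, would give epidioxide F6, and Et3N would give the cyclopropyl hydroxy enone F7. Dess–Martin oxidation would give the cyclopropyl ene‑dione F8. SmI2 cleavage of the exocyclic cyclopropane bond, followed by Et3N equilibration of C5 next to the C6 ketone, would give the trans‑fused 4‑hydroxy‑6,9‑dione F9. There the 4α‑isopropyl group and C6 avoid each other, so the trans fusion is the expected thermodynamic product. Hydroxyl‑directed reduction of the C6 ketone with Me4NBH(OAc)3, hydride delivered from the 4β‑OH, would give 13.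

Step 8. Hydrogen bonding to the 4‑OH may steer singlet oxygen to the wrong face, an ene reaction may compete, or the base may fragment the peroxide towards C6. Fallback, from 11 back to 13: silylation of the tertiary alcohol would give trimethylsilyl ether F10, in which the oxygen shields instead of directs. Photooxygenation would give epidioxide F11. Thiourea reduction, with no base‑induced fragmentation, would give the cis‑6α,9α‑diol F12. Manganese dioxide should oxidise only the less hindered C9 allylic alcohol, giving silyl ether F13, and mild acid would return 13.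

Step 7. The very acidic C5–H may be deprotonated, or the secondary organometallic may reduce the ketone by β‑hydride transfer, instead of adding. Fallback, from 10 back to 13: 2‑propenylcerium, an sp2 nucleophile without β‑hydrogens, would give the isopropenyl carbinol F14. Photooxygenation would give epidioxide F15, and Et3N would give the isopropenyl hydroxy enone F16. Hydrogenation of the 1,1‑disubstituted olefin with Wilkinson's catalyst, which should spare the trisubstituted enone, would give 13.

Step 4. The trienylic zinc alkoxide may ionise under the Lewis‑acidic conditions, or the carbenoid may also attack the diene. Fallback, from 5 back to 13: Corey–Chaykovsky methylenation of enone 5 with dimethylsulfoxonium methylide would give the cyclopropyl ketone in racemic form, rac‑8 F17, without a free carbinol. It is taken through steps 6–8 as the racemate. The resulting alcohol is esterified with (S)‑O‑methylmandelic acid; the (S)‑O‑methylmandelate of 13, F18, is separated from its diastereomer F19 and methanolysed (K2CO3, MeOH) to 13. This costs half of the material.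

## Further compounds

F1 | step 2 | 3‑(4‑methylcyclohexa‑1,4‑dien‑1‑yl)propanoic acid | CC1=CCC(CCC(=O)O)=CC1
F2 | step 2 | 1‑diazo‑4‑(4‑methylcyclohexa‑1,4‑dien‑1‑yl)butan‑2‑one | CC1=CCC(CCC(=O)C=[N+]=[N-])=CC1
F3 | step 2 | tricyclic cyclopropyl ketone (7,10‑dihydro derivative of the norcaradiene form of 4, racemic) | CC1=CCC23CCC(=O)C2C3C1
F4 | step 2 | 8,9‑dibromide of F3 (mixture of isomers) | CC1(Br)C(Br)CC23CCC(=O)C2C3C1
F5 | step 6 | tertiary cyclopropyl carbinol (isopropyl adduct of 8, OH cis to the methano bridge) | CC(C)[C@]1(O)CC[C@]23C[C@@]13C=CC(C)=CC2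
F6 | step 6 | 6α,9α‑epidioxide of F5 | CC(C)[C@]1(O)CC[C@]23C[C@@]13[C@H]1OO[C@@H](C2)C(C)=C1
F7 | step 6 | cyclopropyl 6α‑hydroxy‑7‑en‑9‑one | CC(C)[C@]1(O)CC[C@]23C[C@@]13[C@@H](O)C=C(C)C(=O)C2
F8 | step 6 | cyclopropyl 7‑ene‑6,9‑dione | CC(C)[C@]1(O)CC[C@]23C[C@@]13C(=O)C=C(C)C(=O)C2
F9 | step 6 | trans‑fused 4β‑hydroxydauc‑7‑ene‑6,9‑dione | CC(C)[C@]1(O)CC[C@]2(C)CC(=O)C(C)=CC(=O)[C@@H]12
F10 | step 8 | trimethylsilyl ether of 11 | CC(C)[C@]1(O[Si](C)(C)C)CC[C@]2(C)CC=C(C)C=C[C@@H]12
F11 | step 8 | 6α,9α‑epidioxide of F10 | CC(C)[C@]1(O[Si](C)(C)C)CC[C@]2(C)C[C@@H]3OO[C@@H](C=C3C)[C@@H]12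
F12 | step 8 | cis‑6α,9α‑diol, 4‑O‑trimethylsilyl ether | CC(C)[C@]1(O[Si](C)(C)C)CC[C@]2(C)C[C@H](O)C(C)=C[C@H](O)[C@@H]12
F13 | step 8 | 4‑O‑trimethylsilyl ether of 13 | CC(C)[C@]1(O[Si](C)(C)C)CC[C@]2(C)CC(=O)C(C)=C[C@H](O)[C@@H]12
F14 | step 7 | isopropenyl analogue of 11 | CC(=C)[C@]1(O)CC[C@]2(C)CC=C(C)C=C[C@@H]12
F15 | step 7 | 6α,9α‑epidioxide of F14 | CC(=C)[C@]1(O)CC[C@]2(C)C[C@@H]3OO[C@@H](C=C3C)[C@@H]12
F16 | step 7 | isopropenyl analogue of 13 | CC(=C)[C@]1(O)CC[C@]2(C)CC(=O)C(C)=C[C@H](O)[C@@H]12
F17 | step 4 | rac‑8 (racemic cyclopropyl ketone) | O=C1CCC23CC13C=CC(C)=CC2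
F18 | step 4 | 6‑O‑[(S)‑2‑methoxy‑2‑phenylacetyl] ester of 13 | CO[C@H](C(=O)O[C@H]1C=C(C)C(=O)C[C@@]2(C)CC[C@@](O)(C(C)C)[C@H]12)c1ccccc1
F19 | step 4 | 6‑O‑[(S)‑2‑methoxy‑2‑phenylacetyl] ester of the enantiomer of 13 | CO[C@H](C(=O)O[C@@H]1C=C(C)C(=O)C[C@]2(C)CC[C@](O)(C(C)C)[C@@H]12)c1ccccc1
A1 | alternative 1 | metathesis precursor: cyclopentane with C5–CH(OH)–CH=CH2 and C1–CH2–CH(OH)–C(CH3)=CH2 arms, configuration as in 18 | C=C[C@H](O)[C@H]1[C@](O)(C(C)C)CC[C@]1(C)C[C@@H](O)C(C)=C
A2 | alternative 2 | 3,6‑dimethylcyclohepta‑2,6‑dien‑1‑one | CC1=CC(=O)C=C(C)CC1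
A3 | alternative 2 | (S)‑3,6‑dimethyl‑6‑(4‑methyl‑3‑oxopentyl)cyclohept‑2‑en‑1‑one | CC(C)C(=O)CC[C@]1(C)CCC(C)=CC(=O)C1
A4 | alternative 3 | (S)‑terpinen‑4‑ol | CC1=CC[C@](O)(C(C)C)CC1
A5 | alternative 3 | (R)‑5‑hydroxy‑2‑methyl‑5‑(propan‑2‑yl)cyclopent‑1‑ene‑1‑carbaldehyde | CC1=C(C=O)[C@](O)(C(C)C)CC1
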